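The data are calculated for an exercise, noise included.

A small charge of partner, 40.0% of the starting material charged, went with a flat autumn run: starting material read 61.6% at 5.00 min and 61.0% at 40.0 min.

| flask | starting material | partner | remark | time |
|---|---|---|---|---|
| autumn | 0.40 M | 0.16 M | run made earlier |  |
| noon | 0.40 M | 0.64 M | run made earlier |  |
| dawn | 0.80 M | 0.32 M | run made earlier |  |
| flask | 0.40 M | 0.320 M |  | 50 min |

| run | time / min | starting material / % | product / % |
|---|---|---|---|
| autumn | 5.00 | 61.6 | 17.8 |
| autumn | 15.0 | 60.3 | 15.8 |
| autumn | 25.0 | 61.2 | 17.8 |
| autumn | 40.0 | 61.0 | 15.5 |
| noon | 5.00 | 1.1 | 42.1 |
| noon | 15.0 | 0 | 39.7 |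
| noon | 25.0 | 2.0 | 38.2 |
| noon | 40.0 | 0 | 39.2 |
| dawn | 5.00 | 61.6 | 14.9 |
| dawn | 15.0 | 59.6 | 15.6 |
| dawn | 25.0 | 61.2 | 16.2 |
| dawn | 40.0 | 60.7 | 16.1 |

(standard deviation of a reading: 1 percentage point)

- the reaction counts as stopped when no species that holds the starting material changes by six tenths of a point or more over the second half of the time

- the state of affairs at 50 min: stopped, and by what, or still going (it is still moving / forward and back rates have come level / all of the starting material has reacted / the partner has run out first)
- conversion of starting material at 50 min
- amount of product at 50 min, in percent of the starting material charged
- amount of intermediate C at 50 min, in percent of the starting material charged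

Partner was not read, so I divided the fall of starting material by the partner charged, which took time out. Autumn lost 39.0% of its starting material with a partner charge worth 40.0%, so that ratio read 0.975, and I took the two to react one to one. For the flask I reckoned the reach as 80.0%: the partner charged as a fraction of the starting material charged. The flask held less partner than starting material, so I named partner the limiting reagent and expected the conversion at the stop to equal the reach.

I tested it on the other runs. Dawn had larger charges and a reach of 40.0%, and its starting material read 60.7%. Noon had a reach of 160%, and its starting material read 0%. The autumn gap of 1 percentage point was the size of the scatter of 1 point, so the readings did not call for a balance, and I committed to a stop by lack of partner.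

One number was not enough. The noon readings put product at 40.1% of what reacted, so I expected 32.1% product in the flask. Intermediate C was never read, so I gave it no figure beyond a limit of 47.9%.

The forecast differed on the stop and the conversion: forward and back rates have come level, conversion 77%, product 31%, intermediate C 46%. It said the rest of what reacted “is presumably C”.

The flask gave this at 50 min: the partner has run out first, with 0% of it left. Conversion was 80.0% against a reach of 80.0%, product 31.2%, intermediate C 22.5% and decomposed reagent 26.3%.

    intermediate B → intermediate C (k = 0.0250 /s)
    intermediate A ⇌ intermediate B (K = 2.60, k = 0.0300 /s)
    intermediate B → decomposed reagent (k = 0.110 /s)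
    intermediate B → product (k = 0.200 /s)
    starting material + partner → intermediate A (k = 0.0590 /M/s)
    product ⇌ intermediate C (K = 0.720, k = 0.00470 /s)

Intermediate C stood 24 points below the forecast. The neighbour flask with 0.13 M of partner had a reach of 32.5%, and the same reckoning gave 13.0% product. That neighbour reached conversion 32.5% and product 12.7%, with 0% of its partner left. Its intermediate C was 9.14%.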